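If I charge 40 mM of substrate in place of 10 mM and keep the same mol% of free catalyst, the two flasks look like one recipe at two sizes, yet I do not expect them to end at the same percentage.

substrate 10 mM; gas 0.40 mM (held); free catalyst 2.5 mol%; time 15 h

- amount of product at 15 h, in percent of the substrate charged
- the change that raises the amount of product at 15 h, in percent of the substrate charged most ("none" if none brings more than 2 percentage points) (north-west / south-west / south-east / none)
- amount of product at 15 h, in percent of the substrate charged, after south-east

- north-west: doubling the saturation concentration of gas, all else as stated
- south-west: doubling the amount of free catalyst, all else as stated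
- south-east: doubling the transfer coefficient of step 5, all else as stated

Free catalyst takes up dissolved coupling partner to give intermediate A, A sheds by-product and becomes B, B binds substrate to give C, and C releases product and free catalyst. The coupling partner has to come from the gas, and none is dissolved at the start.

I solve the flask at both ends. With c(coupling partner) near zero, the gas end is the transfer coefficient times csat, 0.00720 mM min⁻¹. With the whole charge of catalyst as C, the catalyst end is the last step's constant times that charge, 0.0155 mM min⁻¹. Each turnover needs both passages in turn, so I add them like resistances in series. One over the sum of the two inverses gives 0.00492 mM min⁻¹, and this is the joined rate.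

The larger flask has the same gas end but a catalyst end of 0.0620 mM min⁻¹, so its joined rate is 0.00645 mM min⁻¹. That is 1.31 times the rate of this flask for 4.00 times the substrate, so the larger flask must stand lower in percent.

Over 15 h the joined rate gives 44.2 % for this flask. My reckoning stops there: it treats the gas end as constant, though the supply really follows csat minus c(coupling partner), so I commit to no figure for the best change or for the south-east flask.

The forecast gives 42 %, chooses south-west and puts the south-east flask at 48.5 %, on the ground that the run is “jointly limited by gas transfer” and the catalyst cycle.

    coupling partner + free catalyst → catalyst intermediate A (k1 = 580 M⁻¹ min⁻¹)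
    catalyst intermediate A ⇌ by-product + catalyst intermediate B (K2 = 0.0038 M, k2 = 0.22 min⁻¹)
    substrate + catalyst intermediate B ⇌ catalyst intermediate C (K3 = 730 M⁻¹, k3 = 21 M⁻¹ min⁻¹)
    catalyst intermediate C → free catalyst + product (k4 = 0.062 min⁻¹)
    gas ⇌ coupling partner, rate k5*(csat - [coupling partner]) (k5 = 0.018 min⁻¹, csat = 0.40 mM)

The flask gives 42.6 % with 57 % of the substrate still unreacted, and 48.7 % after south-east. The best change is south-west, which adds 11 percentage points, against 8.8 points for north-west and 6.1 points for south-east. The mean rate of this flask over 15 h is 0.00473 mM min⁻¹, beside a joined rate of 0.00492 mM min⁻¹. In the flask with 40 mM of substrate, the joined rate of 0.00645 mM min⁻¹ comes to 14.5 % of the substrate over the same time, and that flask stands at 15.1 %.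

(The numbers were chosen freely, and the outcome is calculated.)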